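If a flask slows merely as L runs down in first order, the climb from a quarter of the L charged to half of it takes 1.41 times as long as the climb to that quarter.

| flask | L | Z | X | time |
|---|---|---|---|---|
| zeta | 80.0 mM | 0.160 mM |  |  |
| alpha | 80.0 mM | 0.0800 mM |  |  |
| eta | 240 mM | 0.160 mM |  |  |
| gamma | 80.0 mM | 0.160 mM | 24.0 mM | 30 min |

| run | time / min | [X] / mM |
|---|---|---|
| zeta run | 1.1 | 12.8 |
| zeta run | 3.3 | 24.1 |
| zeta run | 6.2 | 32.6 |
| zeta run | 9.9 | 38.6 |
| zeta run | 14 | 43.6 |
| zeta run | 19 | 48.2 |
| zeta run | 24 | 52.4 |
| zeta run | 30 | 53.8 |
| alpha run | 1.1 | 7.8 |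
| alpha run | 3.3 | 15.2 |
| alpha run | 6.2 | 24.2 |
| alpha run | 9.9 | 29.7 |
| alpha run | 14 | 34.2 |
| alpha run | 19 | 37.8 |
| alpha run | 24 | 41.9 |
| alpha run | 30 | 44.7 |
| eta run | 1.1 | 34.6 |
| eta run | 3.3 | 70.1 |
| eta run | 6.2 | 93.8 |
| eta run | 9.9 | 115.2 |
| eta run | 14 | 130.5 |
| eta run | 19 | 145.3 |
| eta run | 24 | 154.5 |
| eta run | 30 | 164.2 |

(standard deviation of a reading: 0.8 mM)

- Overall: L -> X, with Z as catalyst.
- Constant volume, constant temperature.
- A reading of a species includes what of it is bound.
- An order is taken over about fifteen percent of the charge, up and down.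
- A share of X counts the X that was charged too.

- reaction order in [Z] at the outset, round the charge of the zeta run, defined at two percent of the L turned into X
- reaction order in [L] at the outset, round the charge of the zeta run, defined at two percent of the L turned into X (one fixed amount of X, the same in the runs compared)
- X in the gamma run at 30 min, as a share of the L charged
- which of these the readings show (the substrate kills the catalyst / the substrate is lost by itself / the product ties up the catalyst)

Between its readings the zeta run crossed those two marks near 2.50 min and 11.0 min, so its second climb took 3.40 times as long as its first, and I looked for a second brake.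

I ranked the rates from fastest to slowest. Over the first reading the eta run averaged 31.5 mM min⁻¹, the zeta run 11.6 mM min⁻¹ and the alpha run 7.09 mM min⁻¹. The alpha run, with half the Z, took 6.2 min to reach the 24.2 mM that the zeta run read as 24.1 mM at 3.3 min, and these average rates gave me an order in Z near 0.904. The alpha run's 37.8 mM at 19 min stood beside the zeta run's 38.6 mM at 9.9 min, so its curve followed Z multiplied by time, and I saw no clock of L or Z running by itself. Average rates to similar X, the eta run's first reading against the zeta run's second, gave me an order in L near 1.33. The eta run reached 164.2 mM on the Z that gave 53.8 mM in the zeta run, so I saw no cap set by Z.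

Over their last interval the rates read lower: 1.62 mM min⁻¹ in the eta run, 0.467 mM min⁻¹ in the alpha run and 0.233 mM min⁻¹ in the zeta run. The end of the eta run was the useful rung, at 1.62 mM min⁻¹. There X stood near 159 mM and L near 80.6 mM, about the zeta charge. With about that L and the same Z, the rate read 7.20 times lower than over the zeta run's first reading, where X averaged about 6.40 mM. I took the rate at a given L to go as Xh/(Xh + X), and these two readings gave:

Xh = (X late − ratio × X early)/(ratio − 1) = 18.3 mM

The X at which, at a given L, the rate falls to 0.5 of its value without X I call the brake constant Xh.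

The gamma run at equal X made, Y, holds the zeta run's L, so it runs at s = (Xh + Y)/(Xh + Y + 24.0 mM) of the zeta rate. Its 30 min then equal s × 30 min on the zeta clock. Y depends on that clock, so I went round again:

Y = 43.6 mM, mid-run: s = 0.721, clock 21.6 min

Y = 38.6 mM, read at 9.9 min, near that clock's middle of 10.8 min: s = 0.703, clock 21.1 min

Zeta readings give Y = 50.0 mM, so my share was 92.5%.

The forecast gave 0.9 in Z, 0.92 in L, 98% and "the substrate is lost by itself", holding that “added X changes nothing”. We parted on that point.

The simulation gave 1.0, 1.3, 89.9% and "the product ties up the catalyst".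

    Z + L ⇌ ZL, settled at all times (2.960 L mol⁻¹)
    ZL + L ⇌ ZL2, settled at all times (41.20 L mol⁻¹)
    ZL2 → X + ZL (343.2 min⁻¹)
    Z + X ⇌ ZX, settled at all times (169.0 L mol⁻¹)

In the gamma run, ZL2 made X from the first minute while the charged X held Z as ZX, and with Xh the start stood at 43.3% of the rate without X. The zeta run's last reading, 53.8 mM, puts its rate at 25.4% of that rate at equal L, and the gamma run's 71.9 mM of X at 30 min puts its rate at 20.3%.

Readings and results stem from a simulated flask with made-up constants.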